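## Structural features

The target is a germacranolide: a ten-membered carbocycle (C1–C10) with an α-methylene-γ-butyrolactone (O6, C6, C7, C11, C12, exocyclic C11=C13) trans-fused across C6–C7. The ring holds two trisubstituted olefins, C1=C10 and C4=C5. Both are cis within the ring (their descriptors are E only because C14 and C15 outrank the ring carbons), and they carry the C14 aldehyde and the C15 acetoxymethyl group. Three stereocentres are contiguous: C6 (R, lactone oxygen), C7 (R) and C8 (R, isovalerate). The fourth, the free allylic carbinol C2 (S), is separated from them by C3–C5. The fragile groups are the α-methylene lactone (Michael acceptor, photoreactive), the γ-hydroxy enal, the two esters, and a free O8, which can translactonise onto C12. The real difficulty is a strained medium ring with two cis olefins in which five oxygenated positions (C2, C8, C14, C15, lactone) must be told apart and C2 and C8 must be set on a flexible ring. The key step uses the 1,5-relationship of the oxygen-bearing carbons C2 and C8 across C1=C10 and C9. That pattern is what a retro-aldol opening of a cyclobutene spanning C2–C9 leaves behind, so the ten-membered ring can be grown from a lactone-fused eight-membered ring (C2–C9) by inserting C1 and C10 as an alkyne.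

## Logic of the disconnections

34 is taken back to 33 by lowering C14 from aldehyde to primary allylic alcohol, and 33 to 32 by placing silyl groups on O2 and O14. No skeletal bond is cut. The enal and the free C2 hydroxyl are the most sensitive functions and are unveiled last. The forward demand is an oxidant that takes the primary allylic alcohol and spares the secondary one.

32 goes back to 31 and then 30 by cutting the acyl C–O bonds at O8 and O15. The esters come late because neither survives the lactone enolate needed for C13. The forward demand is acetylation of the primary O15 in the presence of the hindered O8.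

30 goes back to 29 and then to 26 (through 28 and 27) by cutting C11=C13. This removes the Michael acceptor from all earlier chemistry. The forward demand is that the lactone α-CH2 be the only acidic site, so every hydroxyl is silylated, with O8 and O15 carrying groups more labile than those on O2 and O14.

26 goes back through 25, 24 and 23 to 22 by returning the carbinol C–H bonds at C8 and C2 to carbonyls. This gives the 2,8-dione that the key step delivers. The forward demand is reduction of the enone before the saturated ketone, each under catalyst control.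

22 goes back through 21 to 18 and 20. After C2–C9 is re-formed, C1–C2 and C9–C10 are cut, so the ten-membered ring becomes an eight-membered enone plus an alkyne. The cis C1=C10 geometry then comes for free from a cyclobutene. The forward demands are the right orientation of addition, an enol ether located unambiguously at C2, and protonation at C9 after fragmentation.

18 goes back to 17 by cutting the two Si–O bonds. Bridging O15 to the C2 enol oxygen fixes the enol ether regiochemistry by ring size and gives a silyl group that fluoride still removes after C2 has become a tertiary carbinol. 17 goes back to 16 by exchanging the C2 oxygen for the amine and re-silylating O15.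

16 goes back to 15 by cutting C4=C5 (ring-closing metathesis). The E enaminone and the trans lactone hold the two olefins on the same side. The forward demand is closure of an eight-membered ring at a 1,1-disubstituted olefin.

15 goes back through 14 and 13 to 7 and 12 by cutting C2–N and C8–C9. An acyl–alkyne coupling places oxygen at C8 and nitrogen at C2 without any enolate regiochemistry problem at C3. The forward demand is that the base-sensitive acyl lactone is not epimerised or opened.

12 goes back to 10 and 11 by cutting C2–C3, then 10 to 9 and 8 by functional group changes. The forward demand is mono-functionalisation of a symmetrical diol.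

7 goes back to 6 (auxiliary removed), 6 through 5 to 3 and 4 by cutting the lactone C–O bond and the C6–C7 aldol bond, and 3 to 1 and 2. One auxiliary-controlled aldol sets both C6 and C7 in absolute terms.

20 goes back to 19 by cutting O–Si.

## Other disconnections considered

Alternative 1: The cut removes O6–C12 and C11–C12, leaving a C6 hydroxyl and a C7 ethynyl group on the finished ring, with C12 supplied by carbon monoxide. In the forward step PdCl2 with a thiourea ligand under CO would form an alkoxycarbonyl–palladium species at O6, add it across the alkyne and release the α-methylene lactone A1 on protonolysis.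
- In favour: the most fragile unit is made last and without enolate chemistry, so the C8 isovalerate and C15 acetate could already be in place. On protecting-group economy in the endgame this is better than the chosen plan, which needs a silylation/desilylation cycle around the Mannich methylenation.
- Against: it does not address the ten-membered ring, its two cis olefins or the four stereocentres, and it needs a ring with the alkyne trans to O6. The allylic acetate at C15 and the allylic C6–O bond could ionise on any zerovalent palladium formed under CO, and the enal would be exposed to the carbonylation medium.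
- Comparison: mechanistically the cyclocarbonylation of homopropargylic alcohols is as well founded as the Mannich route. Structurally it solves only the lactone, which the chosen plan gets from the first aldol step. It would save about three late steps but move the whole burden to an unspecified ring synthesis.

Alternative 2: The cut is C5–C6, opening the ring to a chain with a C5 alkenyl iodide and a C6 aldehyde. In the forward step CrCl2 with catalytic NiCl2 would generate zerovalent nickel, which inserts into the C–I bond, and transmetallation to an alkenyl species of trivalent chromium followed by addition to the aldehyde would close the ring to A2.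
- In favour: the reaction is chemoselective for aldehydes and tolerates esters and silyl ethers. C2, C7 and C8 would be set in open-chain chemistry, which is better than the chosen plan, where C2 and C8 come from reductions on a medium ring.
- Against: closing a strained ten-membered ring with two cis trisubstituted olefins is costly in entropy and strain and would need high dilution and a large excess of divalent chromium. The C6 configuration would be set in the ring-closing event with uncertain control. The lactone (oxidation at C12, lactonisation) and C13 would remain to be made.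
- Comparison: the chosen plan takes C6 and C7 from an auxiliary aldol and gets the cis olefins from ring constraints. The endgame of Alternative 2 is of similar length, but the linear chain before cyclisation is expected to be longer.

Alternative 3: The cut re-joins C1 to C6, so the ten-membered enone becomes two cis-fused six-membered rings with a tertiary C6 alkoxide and a C10/C14 spiro-epoxide. In the forward step the potassium alkoxide would fragment (Grob): C1–C6 breaks, the C6 carbonyl and C1=C10 form, and the epoxide opens to the C14 alkoxide, giving A3.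
- In favour: six-membered-ring chemistry is predictable, and the fragmentation is concerted, thermal and stereospecific. On scalability it is better than a photochemical step, and on control of the C1=C10 geometry it is the equal of the chosen plan.
- Against: it needs a stereodefined cis-decalin with an extra quaternary carbinol and a spiro-epoxide, the strongly basic conditions dictate ether protecting groups, and A3 still needs a stereoselective C6 reduction, lactone formation and C13. The C4=C5 olefin would sit next to the C6 ketone and could migrate.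
- Comparison: the bond reorganisation is as reliable as the retro-aldol of the chosen plan, but the step count is expected to be clearly higher before and after the fragmentation.

Key step: step 12

Remark: atom labels C1–C15 are those of the germacrane skeleton and are kept for all intermediates (eight-membered compounds are named as 1,10,14-trinorgermacranes with C2 bonded to C9); the lactone is trans-fused and C6 is R throughout, both ring olefins are ring-cis (descriptor E), and the C7 descriptor switches between R and S only through priority changes at C8.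

## Route

Step 1
Reactants: 1 (S)-4-benzyl-1,3-oxazolidin-2-one; 2 methyl 4-chloro-4-oxobutanoate
Product: 3 methyl 4-[(4S)-4-benzyl-2-oxo-1,3-oxazolidin-3-yl]-4-oxobutanoate
Conditions: n-BuLi, THF, −78 °C; 2, −78 → 0 °C
Reagents that add atoms: none
Why: N-acylation of the lithiated oxazolidinone; the acid chloride is far more electrophilic than the methyl ester at −78 °C, so the succinate is desymmetrised as imide and ester.

Step 2
Reactants: 3 methyl 4-[(4S)-4-benzyl-2-oxo-1,3-oxazolidin-3-yl]-4-oxobutanoate; 4 prop-2-enal (acrolein)
Product: 6 (4S)-4-benzyl-3-[(2R,3S)-2-ethenyl-5-oxooxolane-3-carbonyl]-1,3-oxazolidin-2-one, via syn-aldol adduct 5 (not isolated)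
Conditions: Bu2BOTf, i-Pr2NEt, CH2Cl2, −78 → 0 °C; 4, −78 °C; pH 7 buffer, H2O2, MeOH, 0 °C; p-toluenesulfonic acid (cat.), CH2Cl2, rt
Reagents that add atoms: none
Why: Evans syn aldol reaction: enolisation occurs only at the imide α-carbon and gives the Z boron enolate, which adds through a chair Zimmerman–Traxler transition state on the face away from the benzyl group and so sets C7 and C6. The γ-hydroxy ester then lactonises with loss of methanol, and the syn relationship becomes the trans-2,3-disubstituted lactone.

Step 3
Reactants: 6 (4S)-4-benzyl-3-[(2R,3S)-2-ethenyl-5-oxooxolane-3-carbonyl]-1,3-oxazolidin-2-one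
Product: 7 (2R,3S)-2-ethenyl-5-oxooxolane-3-carboxylic acid
Conditions: LiOH, H2O2, THF/H2O, 0 °C; Na2SO3; HCl to pH 2
Reagents that add atoms: hydrogen peroxide, OO (as LiOOH it supplies the hydroxyl oxygen of the acid)
Why: Hydroperoxide attacks the exocyclic imide carbonyl selectively and the auxiliary is released; any lactone opened by hydroxide recloses on acidification to the same five-membered ring, and the thermodynamically preferred trans arrangement is kept.

Step 4
Reactants: 8 2-methylidenepropane-1,3-diol
Product: 9 2-{[(tert-butyldimethylsilyl)oxy]methyl}prop-2-en-1-ol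
Conditions: NaH (1.0 equiv), THF, 0 °C; TBSCl (1.0 equiv)
Reagents that add atoms: tert-butyldimethylsilyl chloride, CC(C)(C)[Si](C)(C)Cl
Why: Monosilylation of a symmetrical diol through its monosodium alkoxide, which reacts once before a second deprotonation can compete.

Step 5
Reactants: 9 2-{[(tert-butyldimethylsilyl)oxy]methyl}prop-2-en-1-ol
Product: 10 {[2-(bromomethyl)prop-2-en-1-yl]oxy}(tert-butyl)dimethylsilane
Conditions: CBr4, PPh3, CH2Cl2, 0 °C
Reagents that add atoms: carbon tetrabromide, BrC(Br)(Br)Br
Why: Appel bromination of a primary allylic alcohol under neutral conditions that leave the silyl ether intact; direct and allylic substitution give the same product because the allyl unit is symmetrical.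

Step 6
Reactants: 10 {[2-(bromomethyl)prop-2-en-1-yl]oxy}(tert-butyl)dimethylsilane; 11 ethynylmagnesium bromide
Product: 12 tert-butyldimethyl[(2-methylidenepent-4-yn-1-yl)oxy]silane
Conditions: 11 (3 equiv), CuBr·SMe2 (5 mol%), THF, 0 °C → rt
Reagents that add atoms: none
Why: Copper-catalysed coupling of an alkynyl Grignard reagent with an allylic bromide forms C2–C3 and gives the skipped enyne; excess Grignard reagent keeps the product as its acetylide and suppresses double allylation and base-induced isomerisation.

Step 7
Reactants: 7 (2R,3S)-2-ethenyl-5-oxooxolane-3-carboxylic acid; 12 tert-butyldimethyl[(2-methylidenepent-4-yn-1-yl)oxy]silane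
Product: 15 (4S,5R)-4-[(2E)-5-{[(tert-butyldimethylsilyl)oxy]methyl}-3-(diethylamino)hexa-2,5-dienoyl]-5-ethenyloxolan-2-one, via acid chloride 13 (not isolated), via ynone 14 (not isolated)
Conditions: (COCl)2, HCONMe2 (cat.), CH2Cl2, 0 °C → rt, evaporate; 12, PdCl2(PPh3)2 (2 mol%), CuI (4 mol%), Et3N (1.1 equiv), THF, rt; Et2NH, rt
Reagents that add atoms: diethylamine, CCNCC
Why: Acyl Sonogashira coupling: zerovalent palladium formed in situ inserts into the C–Cl bond and the copper acetylide transfers the alkyne, forming C8–C9. Conjugate addition of the secondary amine to the ynone in the same flask places nitrogen on C2 and gives the E enaminone (C8 cis to C3). This also removes the acidifying ynone carbonyl next to C7 quickly, so epimerisation or E1cB opening of the lactone is not expected to compete.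

Step 8
Reactants: 15 (4S,5R)-4-[(2E)-5-{[(tert-butyldimethylsilyl)oxy]methyl}-3-(diethylamino)hexa-2,5-dienoyl]-5-ethenyloxolan-2-one
Product: 16 (6R,7S)-15-(tert-butyldimethylsilyloxy)-2-(diethylamino)-8-oxo-1,10,14-trinorgermacra-2(9),4-dien-12,6-olide
Conditions: second-generation Grubbs catalyst RuCl2(=CHPh)(H2IMes)(PCy3) (10 mol%), toluene (2 mM), 80 °C
Reagents that add atoms: none
Why: Ring-closing metathesis between the C6 vinyl group and the 1,1-disubstituted olefin forms C4=C5 with loss of ethene. The E enaminone and the trans lactone hold the two olefins on the same side, and an eight-membered ring can hold the new olefin only as the cis isomer.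

Step 9
Reactants: 16 (6R,7S)-15-(tert-butyldimethylsilyloxy)-2-(diethylamino)-8-oxo-1,10,14-trinorgermacra-2(9),4-dien-12,6-olide
Product: 17 (6R,7S)-15-hydroxy-2,8-dioxo-1,10,14-trinorgermacr-4-en-12,6-olide
Conditions: 1 M HCl, THF, 0 °C → rt
Reagents that add atoms: water, O
Why: Acid hydrolysis of the vinylogous amide (C-protonation at C9, hydrolysis of the iminium ion) gives the cyclic 1,3-dione, and the same medium cleaves the primary silyl ether. The ring prevents the cyclodehydration to a furan that an open-chain γ-hydroxy ketone could undergo.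

Step 10
Reactants: 17 (6R,7S)-15-hydroxy-2,8-dioxo-1,10,14-trinorgermacr-4-en-12,6-olide
Product: 18 (6R,7S)-2,15-(diisopropylsilanediyldioxy)-8-oxo-1,10,14-trinorgermacra-2(9),4-dien-12,6-olide
Conditions: i-Pr2Si(OTf)2, 2,6-lutidine, CH2Cl2, −78 → 0 °C
Reagents that add atoms: diisopropylsilyl bis(trifluoromethanesulfonate), CC(C)[Si](OS(=O)(=O)C(F)(F)F)(OS(=O)(=O)C(F)(F)F)C(C)C
Why: The primary hydroxyl is silylated first, and the tethered silyl triflate can then reach only the C2 oxygen (seven-membered dioxasilepine; O8 would need a nine-membered ring), so the enol ether is fixed as C9=C2 with C8 as the ketone. Vinylogous silyl esters transfer silicon reversibly, so any O8-silylated material should funnel to the cyclic product.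

Step 11
Reactants: 19 prop-2-yn-1-ol
Product: 20 tert-butyl(diphenyl)(prop-2-yn-1-yloxy)silane
Conditions: TBDPSCl, imidazole, CH2Cl2, rt
Reagents that add atoms: tert-butyl(chloro)diphenylsilane, CC(C)(C)[Si](Cl)(c1ccccc1)c1ccccc1
Why: Standard imidazole-promoted silylation of a primary alcohol; the bulky, fluoride-resistant group is chosen to survive the desilylation of step 12 and to bias the orientation of the photoaddition.

Step 12
Reactants: 18 (6R,7S)-2,15-(diisopropylsilanediyldioxy)-8-oxo-1,10,14-trinorgermacra-2(9),4-dien-12,6-olide; 20 tert-butyl(diphenyl)(prop-2-yn-1-yloxy)silane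
Product: 22 (6R,7S)-14-(tert-butyldiphenylsilyloxy)-15-hydroxy-2,8-dioxogermacra-1(10),4-dien-12,6-olide, via cyclobutene photoadduct 21 (not isolated)
Conditions: hν (350 nm, Pyrex), 20 (10 equiv), degassed CH2Cl2, −20 °C; then in the dark Bu4NF, AcOH, THF, 0 °C
Reagents that add atoms: none
Why: De Mayo reaction, an enone–alkyne (2+2) photocycloaddition followed by retro-aldol fragmentation. Excitation of the C8=O/C9=C2 chromophore gives the triplet enone, which adds to the alkyne stepwise through a 1,4-biradical. The four-membered ring closes by collapse of that biradical (C1–C2, then C9–C10), giving cyclobutene 21; the ten-membered ring is not closed end to end but appears when the bond shared by the four- and eight-membered rings (C2–C9) is cut. Fluoride removes the silylene from both oxygens, the C2 cyclobutanol expels the C8 enolate in a strain-driven retro-aldol, and acetic acid protonates that enolate at C9 before it can equilibrate through the dienolate. No new stereocentre survives: C2 and C9 of 21 become a carbonyl carbon and a CH2 group, and C6 and C7 are untouched. The selectivity needed is the orientation (C1 to C2, C10 to C9); it is secured because C2 is fully substituted and flanked by the silylene while C10 carries the bulky silyloxymethyl group, so only the unsubstituted terminus can bond to C2 and a biradical of the other orientation should revert. The cyclobutene olefin can only be cis in the ring, which fixes the C1=C10 geometry. The closest precedents are de Mayo ring expansions of cyclic 3-acyloxy and 3-alkoxy enones with alkynes.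

Step 13
Reactants: 22 (6R,7S)-14-(tert-butyldiphenylsilyloxy)-15-hydroxy-2,8-dioxogermacra-1(10),4-dien-12,6-olide
Product: 23 (2S,6R,7S)-14-(tert-butyldiphenylsilyloxy)-2,15-dihydroxy-8-oxogermacra-1(10),4-dien-12,6-olide
Conditions: (R)-Me-CBS oxazaborolidine (C18H20BNO, 0.3 equiv), catecholborane (2.5 equiv), toluene/CH2Cl2, −78 °C; MeOH
Reagents that add atoms: none
Why: CBS reduction: the catalyst binds the more Lewis-basic enone carbonyl with the alkenyl side (C1) as the large group, and the R catalyst then delivers hydride to the face that gives 2S by 1,2-addition. Catecholborane at −78 °C is expected to leave the less basic, α-branched C8 ketone and the lactone alone.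

Step 14
Reactants: 23 (2S,6R,7S)-14-(tert-butyldiphenylsilyloxy)-2,15-dihydroxy-8-oxogermacra-1(10),4-dien-12,6-olide
Product: 24 (2S,6R,7S)-2,15-bis(tert-butyldimethylsilyloxy)-14-(tert-butyldiphenylsilyloxy)-8-oxogermacra-1(10),4-dien-12,6-olide
Conditions: TBSCl (3 equiv), imidazole, DMF, 0 °C → rt
Reagents that add atoms: tert-butyldimethylsilyl chloride, CC(C)(C)[Si](C)(C)Cl
Why: Imidazole-promoted silylation of the primary and the secondary allylic hydroxyl; trapping O2 also draws any transannular O2–C8 hemiketal back to the open keto form.

Step 15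
Reactants: 24 (2S,6R,7S)-2,15-bis(tert-butyldimethylsilyloxy)-14-(tert-butyldiphenylsilyloxy)-8-oxogermacra-1(10),4-dien-12,6-olide
Product: 25 (2S,6R,7R,8R)-2,15-bis(tert-butyldimethylsilyloxy)-14-(tert-butyldiphenylsilyloxy)-8-hydroxygermacra-1(10),4-dien-12,6-olide
Conditions: (S)-Me-CBS oxazaborolidine (C18H20BNO, 0.5 equiv), BH3·SMe2 (1.0 equiv), THF, −30 °C; MeOH
Reagents that add atoms: none
Why: CBS reduction with the branched C7 as the large group and the C9 methylene as the small one, so the S catalyst should give 8R. Felkin–Anh attack on the outer face of the ring, anti to C6, points the same way, so catalyst and substrate are expected to reinforce each other.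

Step 16
Reactants: 25 (2S,6R,7R,8R)-2,15-bis(tert-butyldimethylsilyloxy)-14-(tert-butyldiphenylsilyloxy)-8-hydroxygermacra-1(10),4-dien-12,6-olide
Product: 26 (2S,6R,7S,8R)-2,15-bis(tert-butyldimethylsilyloxy)-14-(tert-butyldiphenylsilyloxy)-8-(triethylsilyloxy)germacra-1(10),4-dien-12,6-olide
Conditions: Et3SiOTf, 2,6-lutidine, CH2Cl2, −78 °C
Reagents that add atoms: triethylsilyl trifluoromethanesulfonate, CC[Si](CC)(CC)OS(=O)(=O)C(F)(F)F
Why: The silyl triflate silylates the hindered secondary alcohol at low temperature; blocking O8 prevents translactonisation onto C12 under the basic conditions of step 17.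

Step 17
Reactants: 26 (2S,6R,7S,8R)-2,15-bis(tert-butyldimethylsilyloxy)-14-(tert-butyldiphenylsilyloxy)-8-(triethylsilyloxy)germacra-1(10),4-dien-12,6-olide
Product: 29 (2S,6R,7S,8R)-2,15-bis(tert-butyldimethylsilyloxy)-14-(tert-butyldiphenylsilyloxy)-8-(triethylsilyloxy)germacra-1(10),4,11(13)-trien-12,6-olide, via Mannich base 27 (not isolated), via ammonium iodide 28 (not isolated)
Conditions: LiN(SiMe3)2, THF, −78 °C; [CH2=NMe2]I, −78 → 0 °C; CH3I, MeOH, rt; NaHCO3 (aq), EtOAc, rt
Reagents that add atoms: Eschenmoser's salt (N,N-dimethylmethylideneammonium iodide), C[N+](C)=C.[I-]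
Why: α-Methylenation of a lactone by the Mannich route: the lactone α-CH2 is the only acidic site, its lithium enolate adds to the iminium ion at C11, and N-methylation followed by E1cB loss of trimethylamine gives the exocyclic olefin. The C11 configuration of the intermediates is irrelevant.

Step 18
Reactants: 29 (2S,6R,7S,8R)-2,15-bis(tert-butyldimethylsilyloxy)-14-(tert-butyldiphenylsilyloxy)-8-(triethylsilyloxy)germacra-1(10),4,11(13)-trien-12,6-olide
Product: 30 (2S,6R,7R,8R)-2-(tert-butyldimethylsilyloxy)-14-(tert-butyldiphenylsilyloxy)-8,15-dihydroxygermacra-1(10),4,11(13)-trien-12,6-olide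
Conditions: camphor-10-sulfonic acid (0.1 equiv), MeOH/CH2Cl2, 0 °C
Reagents that add atoms: none
Why: Acid-catalysed methanolysis removes the secondary triethylsilyl ether and the primary tert-butyldimethylsilyl ether much faster than the secondary tert-butyldimethylsilyl ether at O2 or the tert-butyldiphenylsilyl ether at O14; methanol does not add to the methylene lactone without base.

Step 19
Reactants: 30 (2S,6R,7R,8R)-2-(tert-butyldimethylsilyloxy)-14-(tert-butyldiphenylsilyloxy)-8,15-dihydroxygermacra-1(10),4,11(13)-trien-12,6-olide
Product: 31 (2S,6R,7R,8R)-15-acetoxy-2-(tert-butyldimethylsilyloxy)-14-(tert-butyldiphenylsilyloxy)-8-hydroxygermacra-1(10),4,11(13)-trien-12,6-olide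
Conditions: AcCl (1.1 equiv), 2,4,6-collidine, CH2Cl2, −78 °C
Reagents that add atoms: acetyl chloride, CC(Cl)=O
Why: Acylation with acetyl chloride and a hindered pyridine base at −78 °C is selective for primary over secondary alcohols, and O8 is additionally shielded by the ring fusion.

Step 20
Reactants: 31 (2S,6R,7R,8R)-15-acetoxy-2-(tert-butyldimethylsilyloxy)-14-(tert-butyldiphenylsilyloxy)-8-hydroxygermacra-1(10),4,11(13)-trien-12,6-olide
Product: 32 (2S,6R,7R,8R)-15-acetoxy-2-(tert-butyldimethylsilyloxy)-14-(tert-butyldiphenylsilyloxy)-8-(3-methylbutanoyloxy)germacra-1(10),4,11(13)-trien-12,6-olide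
Conditions: (i-BuCO)2O, 4-(dimethylamino)pyridine, Et3N, CH2Cl2, 0 °C → rt
Reagents that add atoms: 3-methylbutanoic anhydride, CC(C)CC(=O)OC(=O)CC(C)C
Why: Acylation of the remaining secondary alcohol with the anhydride under nucleophilic catalysis proceeds with retention at C8; once O8 is acylated the lactone can no longer translactonise.

Step 21
Reactants: 32 (2S,6R,7R,8R)-15-acetoxy-2-(tert-butyldimethylsilyloxy)-14-(tert-butyldiphenylsilyloxy)-8-(3-methylbutanoyloxy)germacra-1(10),4,11(13)-trien-12,6-olide
Product: 33 (2S,6R,7R,8R)-15-acetoxy-2,14-dihydroxy-8-(3-methylbutanoyloxy)germacra-1(10),4,11(13)-trien-12,6-olide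
Conditions: HF·pyridine, pyridine, THF, 0 °C → rt
Reagents that add atoms: none
Why: Buffered hydrogen fluoride cleaves both remaining silyl ethers and is non-basic, so the two esters and the methylene lactone are not touched and no acyl migration is expected.

Step 22
Reactants: 33 (2S,6R,7R,8R)-15-acetoxy-2,14-dihydroxy-8-(3-methylbutanoyloxy)germacra-1(10),4,11(13)-trien-12,6-olide
Product: 34 (2S,6R,7R,8R)-15-acetoxy-2-hydroxy-8-(3-methylbutanoyloxy)-14-oxogermacra-1(10),4,11(13)-trien-12,6-olide (target)
Conditions: 2,2,6,6-tetramethylpiperidin-1-oxyl (0.2 equiv), PhI(OAc)2 (1.2 equiv), CH2Cl2, rt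
Reagents that add atoms: none
Why: Oxoammonium-mediated oxidation takes the unhindered primary allylic alcohol far faster than the secondary one and stops at the aldehyde. The formyl group is trans to C2 on the olefin, so no lactol can form.

## Compound list

1 | (S)-4-benzyl-1,3-oxazolidin-2-one | O=C1N[C@@H](Cc2ccccc2)CO1 | starting material
2 | methyl 4-chloro-4-oxobutanoate | COC(=O)CCC(Cl)=O | starting material
3 | methyl 4-[(4S)-4-benzyl-2-oxo-1,3-oxazolidin-3-yl]-4-oxobutanoate | COC(=O)CCC(=O)N1C(=O)OC[C@@H]1Cc1ccccc1 | intermediate
4 | prop-2-enal (acrolein) | C=CC=O | starting material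
5 | methyl (3S,4R)-3-[(4S)-4-benzyl-2-oxo-1,3-oxazolidine-3-carbonyl]-4-hydroxyhex-5-enoate (syn-aldol adduct, not isolated) | C=C[C@@H](O)[C@H](CC(=O)OC)C(=O)N1C(=O)OC[C@@H]1Cc1ccccc1 | intermediate
6 | (4S)-4-benzyl-3-[(2R,3S)-2-ethenyl-5-oxooxolane-3-carbonyl]-1,3-oxazolidin-2-one | C=C[C@H]1OC(=O)C[C@@H]1C(=O)N1C(=O)OC[C@@H]1Cc1ccccc1 | intermediate
7 | (2R,3S)-2-ethenyl-5-oxooxolane-3-carboxylic acid | C=C[C@H]1OC(=O)C[C@@H]1C(=O)O | intermediate
8 | 2-methylidenepropane-1,3-diol | C=C(CO)CO | starting material
9 | 2-{[(tert-butyldimethylsilyl)oxy]methyl}prop-2-en-1-ol | C=C(CO)CO[Si](C)(C)C(C)(C)C | intermediate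
10 | {[2-(bromomethyl)prop-2-en-1-yl]oxy}(tert-butyl)dimethylsilane | C=C(CBr)CO[Si](C)(C)C(C)(C)C | intermediate
11 | ethynylmagnesium bromide | C#C[Mg]Br | starting material
12 | tert-butyldimethyl[(2-methylidenepent-4-yn-1-yl)oxy]silane | C#CCC(=C)CO[Si](C)(C)C(C)(C)C | intermediate
13 | (2R,3S)-2-ethenyl-5-oxooxolane-3-carbonyl chloride (not isolated) | C=C[C@H]1OC(=O)C[C@@H]1C(Cl)=O | intermediate
14 | (4S,5R)-4-[5-{[(tert-butyldimethylsilyl)oxy]methyl}hex-5-en-2-ynoyl]-5-ethenyloxolan-2-one (ynone, not isolated) | C=C[C@H]1OC(=O)C[C@@H]1C(=O)C#CCC(=C)CO[Si](C)(C)C(C)(C)C | intermediate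
15 | (4S,5R)-4-[(2E)-5-{[(tert-butyldimethylsilyl)oxy]methyl}-3-(diethylamino)hexa-2,5-dienoyl]-5-ethenyloxolan-2-one | C=C[C@H]1OC(=O)C[C@@H]1C(=O)/C=C(/N(CC)CC)CC(=C)CO[Si](C)(C)C(C)(C)C | intermediate
16 | (6R,7S)-15-(tert-butyldimethylsilyloxy)-2-(diethylamino)-8-oxo-1,10,14-trinorgermacra-2(9),4-dien-12,6-olide (trans lactone, ring-cis olefins) | O=C1/C=C(N(CC)CC)\C/C(CO[Si](C)(C)C(C)(C)C)=C\[C@H]2OC(=O)C[C@H]12 | intermediate
17 | (6R,7S)-15-hydroxy-2,8-dioxo-1,10,14-trinorgermacr-4-en-12,6-olide | O=C1CC(=O)C/C(CO)=C\[C@H]2OC(=O)C[C@H]12 | intermediate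
18 | (6R,7S)-2,15-(diisopropylsilanediyldioxy)-8-oxo-1,10,14-trinorgermacra-2(9),4-dien-12,6-olide (key-step precursor; C2 enol oxygen bridged to O15) | O=C1/C=C2\C/C(=C\[C@H]3OC(=O)C[C@H]13)CO[Si](C(C)C)(C(C)C)O2 | intermediate
19 | prop-2-yn-1-ol | C#CCO | starting material
20 | tert-butyl(diphenyl)(prop-2-yn-1-yloxy)silane | C#CCO[Si](c1ccccc1)(c1ccccc1)C(C)(C)C | intermediate
21 | cyclobutene photoadduct of 18 and 20 (C1–C2 and C9–C10 formed, C2–C9 still intact; C2/C9 ring-fusion configuration not defined; not isolated) | O=C1C2C(CO[Si](c3ccccc3)(c3ccccc3)C(C)(C)C)=CC24C/C(=C\[C@H]5OC(=O)C[C@H]15)CO[Si](C(C)C)(C(C)C)O4 | intermediate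
22 | (6R,7S)-14-(tert-butyldiphenylsilyloxy)-15-hydroxy-2,8-dioxogermacra-1(10),4-dien-12,6-olide (key-step product) | O=C1O[C@@H]2/C=C(/CO)CC(=O)/C=C(/CO[Si](c3ccccc3)(c3ccccc3)C(C)(C)C)CC(=O)[C@H]2C1 | intermediate
23 | (2S,6R,7S)-14-(tert-butyldiphenylsilyloxy)-2,15-dihydroxy-8-oxogermacra-1(10),4-dien-12,6-olide | O=C1O[C@@H]2/C=C(/CO)C[C@H](O)/C=C(/CO[Si](c3ccccc3)(c3ccccc3)C(C)(C)C)CC(=O)[C@H]2C1 | intermediate
24 | (2S,6R,7S)-2,15-bis(tert-butyldimethylsilyloxy)-14-(tert-butyldiphenylsilyloxy)-8-oxogermacra-1(10),4-dien-12,6-olide | O=C1O[C@@H]2/C=C(/CO[Si](C)(C)C(C)(C)C)C[C@H](O[Si](C)(C)C(C)(C)C)/C=C(/CO[Si](c3ccccc3)(c3ccccc3)C(C)(C)C)CC(=O)[C@H]2C1 | intermediate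
25 | (2S,6R,7R,8R)-2,15-bis(tert-butyldimethylsilyloxy)-14-(tert-butyldiphenylsilyloxy)-8-hydroxygermacra-1(10),4-dien-12,6-olide | O=C1O[C@@H]2/C=C(/CO[Si](C)(C)C(C)(C)C)C[C@H](O[Si](C)(C)C(C)(C)C)/C=C(/CO[Si](c3ccccc3)(c3ccccc3)C(C)(C)C)C[C@@H](O)[C@H]2C1 | intermediate
26 | (2S,6R,7S,8R)-2,15-bis(tert-butyldimethylsilyloxy)-14-(tert-butyldiphenylsilyloxy)-8-(triethylsilyloxy)germacra-1(10),4-dien-12,6-olide | O=C1O[C@@H]2/C=C(/CO[Si](C)(C)C(C)(C)C)C[C@H](O[Si](C)(C)C(C)(C)C)/C=C(/CO[Si](c3ccccc3)(c3ccccc3)C(C)(C)C)C[C@@H](O[Si](CC)(CC)CC)[C@H]2C1 | intermediate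
27 | 13-(dimethylamino) Mannich base of 26 (C11 epimers; not isolated) | CN(C)CC1C(=O)O[C@@H]2/C=C(/CO[Si](C)(C)C(C)(C)C)C[C@H](O[Si](C)(C)C(C)(C)C)/C=C(/CO[Si](c3ccccc3)(c3ccccc3)C(C)(C)C)C[C@@H](O[Si](CC)(CC)CC)[C@@H]12 | intermediate
28 | trimethylammonium iodide of 27 (not isolated) | C[N+](C)(C)CC1C(=O)O[C@@H]2/C=C(/CO[Si](C)(C)C(C)(C)C)C[C@H](O[Si](C)(C)C(C)(C)C)/C=C(/CO[Si](c3ccccc3)(c3ccccc3)C(C)(C)C)C[C@@H](O[Si](CC)(CC)CC)[C@@H]12.[I-] | intermediate
29 | (2S,6R,7S,8R)-2,15-bis(tert-butyldimethylsilyloxy)-14-(tert-butyldiphenylsilyloxy)-8-(triethylsilyloxy)germacra-1(10),4,11(13)-trien-12,6-olide | C=C1C(=O)O[C@@H]2/C=C(/CO[Si](C)(C)C(C)(C)C)C[C@H](O[Si](C)(C)C(C)(C)C)/C=C(/CO[Si](c3ccccc3)(c3ccccc3)C(C)(C)C)C[C@@H](O[Si](CC)(CC)CC)[C@@H]12 | intermediate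
30 | (2S,6R,7R,8R)-2-(tert-butyldimethylsilyloxy)-14-(tert-butyldiphenylsilyloxy)-8,15-dihydroxygermacra-1(10),4,11(13)-trien-12,6-olide | C=C1C(=O)O[C@@H]2/C=C(/CO)C[C@H](O[Si](C)(C)C(C)(C)C)/C=C(/CO[Si](c3ccccc3)(c3ccccc3)C(C)(C)C)C[C@@H](O)[C@@H]12 | intermediate
31 | (2S,6R,7R,8R)-15-acetoxy-2-(tert-butyldimethylsilyloxy)-14-(tert-butyldiphenylsilyloxy)-8-hydroxygermacra-1(10),4,11(13)-trien-12,6-olide | C=C1C(=O)O[C@@H]2/C=C(/COC(C)=O)C[C@H](O[Si](C)(C)C(C)(C)C)/C=C(/CO[Si](c3ccccc3)(c3ccccc3)C(C)(C)C)C[C@@H](O)[C@@H]12 | intermediate
32 | (2S,6R,7R,8R)-15-acetoxy-2-(tert-butyldimethylsilyloxy)-14-(tert-butyldiphenylsilyloxy)-8-(3-methylbutanoyloxy)germacra-1(10),4,11(13)-trien-12,6-olide | C=C1C(=O)O[C@@H]2/C=C(/COC(C)=O)C[C@H](O[Si](C)(C)C(C)(C)C)/C=C(/CO[Si](c3ccccc3)(c3ccccc3)C(C)(C)C)C[C@@H](OC(=O)CC(C)C)[C@@H]12 | intermediate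
33 | (2S,6R,7R,8R)-15-acetoxy-2,14-dihydroxy-8-(3-methylbutanoyloxy)germacra-1(10),4,11(13)-trien-12,6-olide | C=C1C(=O)O[C@@H]2/C=C(/COC(C)=O)C[C@H](O)/C=C(/CO)C[C@@H](OC(=O)CC(C)C)[C@@H]12 | intermediate
34 | (2S,6R,7R,8R)-15-acetoxy-2-hydroxy-8-(3-methylbutanoyloxy)-14-oxogermacra-1(10),4,11(13)-trien-12,6-olide | C=C1C(=O)O[C@@H]2/C=C(/COC(C)=O)C[C@H](O)/C=C(/C=O)C[C@@H](OC(=O)CC(C)C)[C@@H]12 | target

## Step count and least certain steps

Total: 22 steps. Longest linear sequence: 18 steps (steps 1–3, 7–10 and 12–22; the branch through steps 4–6 is equally long, and step 11 is a one-step side branch).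

Step 12 (key step). Three processes could defeat it: geometric isomerisation of the excited eight-membered enone or its reaction with the internal C4=C5 olefin instead of capture by the alkyne; addition in the reverse orientation, since both biradical pathways are open to a 3-oxy enone; and olefin migration to C9=C10 if the dienolate equilibrates during desilylation. The fallback is a thermal route to the same bonds. It sets out from 17 and 20 and returns at 22. A rhenium carbonyl catalyst, [ReBr(CO)3(thf)]2, in toluene at about 50 °C should add the dione through C9 to the internal alkyne carbon, the alkenyl–metal species should add to the less hindered C2 carbonyl, and the resulting cyclobutenol should fragment as in the photochemical route. This is the reaction type known for alkyne insertion into cyclic β-keto esters. It makes no compound outside the list (F0).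

Step 8. Intermolecular metathesis and catalyst decay (with olefin migration) may outrun closure of a strained eight-membered ring at a 1,1-disubstituted olefin. The fallback changes the substrate into a templated one. It sets out from 15 and returns at 18. Buffered hydrolysis (aqueous AcOH, then HF·pyridine, kept mild to avoid furan formation) would give the acyclic hydroxy diketone F1. i-Pr2Si(OTf)2 with 2,6-lutidine would tie O15 to the C2 enol oxygen as the seven-membered silylene enol ether F2. Ring-closing metathesis of this pre-folded diene would then form C4=C5 and deliver 18 directly, bypassing 16 and 17.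

Step 10. Intermolecular silyl transfer could give oligomeric silyl ethers, or the strained cyclic enol silyl ether could hydrolyse on isolation. The fallback drops the tether and relies on steric differentiation of the two carbonyls. It sets out from 17 and returns at 22. Et3SiOTf and Et3N would silylate O15 and the less hindered enol oxygen at C2 (the C8 oxygen is flanked by the ring-fusion carbon), giving the bis(triethylsilyl) vinylogous ester F3. Irradiation with 20 would give the cyclobutene adduct F4, and Bu4NF with AcOH would remove both triethylsilyl groups and trigger the same fragmentation to 22.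

Step 13. The catalyst may fail to discriminate between the enone and the C8 ketone, or the ring conformation may override the catalyst and reverse the facial selectivity. The fallback corrects the configuration by substitution instead of reduction. It sets out from 22 and returns at 23. If the 2R diol F5 is the main product, a Mitsunobu reaction with chloroacetic acid (DIAD, PPh3) would acylate O15 and invert C2, giving the bis(chloroacetate) F6. Thiourea with NaHCO3 in EtOH would then remove both chloroacetyl groups under nearly neutral conditions to give 23.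

Step 15. Hydride delivery to the inner face (giving 8S) or enolisation of the β,γ-unsaturated ketone with olefin migration are the likely failures. The fallback again uses inversion. It sets out from 24 and returns at 25. The 8S alcohol F7, the only free hydroxyl at that stage, would be converted by a Mitsunobu reaction with chloroacetic acid into the 8R chloroacetate F8, and thiourea with NaHCO3 would release 25.

## Further compounds

F0 | step 12 | none | none
F1 | step 8 | (4S,5R)-5-ethenyl-4-[5-(hydroxymethyl)-3-oxohex-5-enoyl]oxolan-2-one (acyclic hydroxy diketone) | C=C[C@H]1OC(=O)C[C@@H]1C(=O)CC(=O)CC(=C)CO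
F2 | step 8 | seven-membered diisopropylsilylene enol ether of F1 (O15–Si–O2 bridge, C8 cis to C3 on C9=C2) | C=C[C@H]1OC(=O)C[C@@H]1C(=O)/C=C1\CC(=C)CO[Si](C(C)C)(C(C)C)O1
F3 | step 10 | (6R,7S)-2,15-bis(triethylsilyloxy)-8-oxo-1,10,14-trinorgermacra-2(9),4-dien-12,6-olide | O=C1/C=C(O[Si](CC)(CC)CC)\C/C(CO[Si](CC)(CC)CC)=C\[C@H]2OC(=O)C[C@H]12
F4 | step 10 | cyclobutene photoadduct of F3 and 20 (C2/C9 configuration not defined; not isolated) | O=C1C2C(CO[Si](c3ccccc3)(c3ccccc3)C(C)(C)C)=CC2(O[Si](CC)(CC)CC)C/C(CO[Si](CC)(CC)CC)=C\[C@H]2OC(=O)C[C@H]12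
F5 | step 13 | (2R,6R,7S)-14-(tert-butyldiphenylsilyloxy)-2,15-dihydroxy-8-oxogermacra-1(10),4-dien-12,6-olide (C2 epimer of 23) | O=C1O[C@@H]2/C=C(/CO)C[C@@H](O)/C=C(/CO[Si](c3ccccc3)(c3ccccc3)C(C)(C)C)CC(=O)[C@H]2C1
F6 | step 13 | (2S,6R,7S)-14-(tert-butyldiphenylsilyloxy)-2,15-bis(chloroacetoxy)-8-oxogermacra-1(10),4-dien-12,6-olide | O=C1O[C@@H]2/C=C(/COC(=O)CCl)C[C@H](OC(=O)CCl)/C=C(/CO[Si](c3ccccc3)(c3ccccc3)C(C)(C)C)CC(=O)[C@H]2C1
F7 | step 15 | (2S,6R,7R,8S)-2,15-bis(tert-butyldimethylsilyloxy)-14-(tert-butyldiphenylsilyloxy)-8-hydroxygermacra-1(10),4-dien-12,6-olide (C8 epimer of 25) | O=C1O[C@@H]2/C=C(/CO[Si](C)(C)C(C)(C)C)C[C@H](O[Si](C)(C)C(C)(C)C)/C=C(/CO[Si](c3ccccc3)(c3ccccc3)C(C)(C)C)C[C@H](O)[C@H]2C1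
F8 | step 15 | (2S,6R,7R,8R)-2,15-bis(tert-butyldimethylsilyloxy)-14-(tert-butyldiphenylsilyloxy)-8-(chloroacetoxy)germacra-1(10),4-dien-12,6-olide | O=C1O[C@@H]2/C=C(/CO[Si](C)(C)C(C)(C)C)C[C@H](O[Si](C)(C)C(C)(C)C)/C=C(/CO[Si](c3ccccc3)(c3ccccc3)C(C)(C)C)C[C@@H](OC(=O)CCl)[C@H]2C1
A1 | alternative 1 | C2 tert-butyldimethylsilyl ether of the target, (2S,6R,7R,8R) | C=C1C(=O)O[C@@H]2/C=C(/COC(C)=O)C[C@H](O[Si](C)(C)C(C)(C)C)/C=C(/C=O)C[C@@H](OC(=O)CC(C)C)[C@@H]12
A2 | alternative 2 | ten-membered C6 allylic alcohol with 15-acetoxy, 2-(tert-butyldimethylsilyloxy), 14- and 12-(triethylsilyloxy), 8-(3-methylbutanoyloxy) and C11=C13 groups | O[C@@H]1/C=C(/COC(C)=O)C[C@H](O[Si](C)(C)C(C)(C)C)/C=C(/CO[Si](CC)(CC)CC)C[C@@H](OC(=O)CC(C)C)[C@H]1C(=C)CO[Si](CC)(CC)CC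
A3 | alternative 3 | cyclodeca-1(10),4-dien-6-one with free 14-hydroxyl, 15-(4-methoxybenzyloxy), 2-(tert-butyldimethylsilyloxy), 8-(methoxymethoxy) and 12-(triethylsilyloxy) groups | O=C1/C=C(/COCc2ccc(OC)cc2)C[C@H](O[Si](C)(C)C(C)(C)C)/C=C(/CO)C[C@@H](OCOC)[C@H]1C(=C)CO[Si](CC)(CC)CC
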